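The 14-membered ring is disconnected by drawing C1, C2, C3, C13 and C14 as a cyclopentene (extra C13–C3 bond) that carries the C15–C16 acetic acid arm on C1. Iodolactonisation of this (S)-cyclopent-2-enylacetic acid closes the γ-lactone and forms the C14–O bond in one operation. It exploits the cis C1/C14 junction of the butyrolactone ring: a five-five bicycle can only be cis-fused, so C1 alone dictates C14. Elimination and ozonolysis then open the template at C13=C3; the C3 aldehyde grows the oxolane arm, the C13 aldehyde the crotyl arm, and ring-closing metathesis at C10–C11 completes the macrocycle.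

Key step: step 1

Remarks on the chemistry (assumptions):
- Numbering: C1 lactone CH, C14 lactone OCH, C13 CHOAc, C12 CHMe, C9–C11 CH2, C8 C(Me)OAc, C7 and C4 oxolane carbons, C5–C6 CH2, C3 CHOH, C2 CH2, C15 lactone α-carbon, C16 C=O, C17 exocyclic CH2.
- Target configuration: 1S,3R,4S,7R,8S,12S,13R,14R. O13/O14 and O13/Me12 are syn; O3/O4 and O7/O8 are anti along the ring chain; the oxolane is 2,5-cis.
- Structure check: (S)-acid 1 maps onto C1 (S), and the cis-fused iodolactone 2 (iodine trans to the ring oxygen) onto C14 (R). Both structures stand unchanged.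
- Assumption: enantiopure acid 1 is purchased (otherwise resolved from the racemate).
- Design choice: lactone enolate chemistry cannot be run once the two acetates are present. C17 is therefore installed early as CH2OBn (step 3) and unveiled by β-elimination after acetylation (step 23). C15 is a transient stereocentre (R expected).

Step 1
Reactants: 1 (S)-cyclopent-2-enylacetic acid
Product: 2 (3aS,6R,6aR)-6-iodohexahydro-2H-cyclopenta[b]furan-2-one (cis-fused iodolactone; iodine on C13, trans to the ring oxygen)
Conditions: I2, KI, NaHCO3, H2O–THF, 0 °C to rt, dark; Na2S2O3 wash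
Reagents that add atoms: iodine, II
Why: Iodine adds reversibly to the C13=C14 double bond of the carboxylate, and the iodonium ion is opened at C14 by the carboxylate oxygen (iodolactonisation of a γ,δ-unsaturated acid, the classical halolactonisation). The γ-lactone closes in the 5-exo mode at the proximal alkene carbon C14; 6-endo attack at C13 would give a strained bridged δ-lactone. C14 is controlled by C1, because the two-atom tether reaches only the alkene face on which it sits, so the new C14–O bond is cis to the C1–C15 bond and the bicyclo[3.3.0] system is cis-fused. Anti opening of the iodonium ion places iodine on C13 trans to the ring oxygen; this centre is removed in step 2. The step needs γ- over δ-regioselectivity and face selectivity, both secured by the short tether under kinetic (bicarbonate) conditions.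

Step 2
Reactants: 2 iodolactone
Product: 3 (3aS,6aR)-3,3a,4,6a-tetrahydro-2H-cyclopenta[b]furan-2-one (cis-fused lactone with the C13=C3 double bond)
Conditions: DBU, THF, reflux
Reagents that add atoms: none
Why: E2 dehydroiodination; the C13–I bond is anti-periplanar only to a C3–H (C14–H is cis to iodine), so the C13=C3 alkene forms and not the enol ether.

Step 3
Reactants: 3 alkene lactone
Product: 4 (3R,3aS,6aS)-3-(benzyloxymethyl)-3,3a,4,6a-tetrahydro-2H-cyclopenta[b]furan-2-one (CH2OBn on C15, exo)
Conditions: LiN(i-Pr)2, THF, −78 °C; BnOCH2Cl, −78 to −40 °C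
Reagents that add atoms: benzyl chloromethyl ether, ClCOCc1ccccc1
Why: Lactone enolate alkylation; the electrophile approaches the convex face of the cis-fused bicycle (trans to the cyclopentene ring), giving C15 (R) and installing C17 in protected form.

Step 4
Reactants: 4 benzyloxymethyl lactone
Product: 7 2-[(2R,3S,4R)-4-(benzyloxymethyl)-2-(dimethoxymethyl)-5-oxooxolan-3-yl]acetaldehyde (C3 aldehyde/C13 dimethyl acetal), via methoxyhydroperoxide aldehyde 5 (not isolated), via methoxyhydroperoxide acetal 6 (not isolated)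
Conditions: O3, CH2Cl2–MeOH (5:1), −78 °C; then TsOH·H2O (10 mol%), −78 °C to rt; then NaHCO3, Me2S, rt
Reagents that add atoms: ozone, [O-][O+]=O; methanol, CO
Why: Criegee ozonolysis with unsymmetrical work-up; the primary ozonide should fragment with the carbonyl oxide at C3, remote from the electron-withdrawing C14 acyloxy group, where methanol traps it as the methoxy hydroperoxide, while acid converts the free C13 aldehyde into its dimethyl acetal before dimethyl sulfide reduces the hydroperoxide to the C3 aldehyde; C1, C14 and C15 are untouched.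

Step 5
Reactants: 7 aldehyde acetal
Product: 8 (E)-4-[(2R,3S,4R)-4-(benzyloxymethyl)-2-(dimethoxymethyl)-5-oxooxolan-3-yl]-2-methylbut-2-enal (C3=C4, C5 aldehyde)
Conditions: Ph3P=C(CH3)CHO, toluene, 80 °C
Reagents that add atoms: 2-(triphenylphosphoranylidene)propanal, CC(C=O)=P(c1ccccc1)(c1ccccc1)c1ccccc1
Why: Wittig olefination with a formyl-stabilised ylide gives the E-trisubstituted enal under thermodynamic control, and the neutral conditions spare lactone and acetal.

Step 6
Reactants: 8 enal
Product: 9 the corresponding (E)-allylic alcohol (C5 OH)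
Conditions: NaBH4, CeCl3·7H2O, MeOH, −40 °C
Reagents that add atoms: none
Why: Luche reduction is 1,2-selective for the enal and leaves the lactone untouched at low temperature.

Step 7
Reactants: 9 allylic alcohol
Product: 10 the corresponding (E)-allylic bromide (C5 Br)
Conditions: CBr4, PPh3, CH2Cl2, −20 to 0 °C
Reagents that add atoms: tetrabromomethane, BrC(Br)(Br)Br
Why: Appel reaction; SN2 displacement of the primary alkoxyphosphonium ion gives the bromide without allylic transposition or loss of E geometry.

Step 8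
Reactants: 11 (R)-lactic acid; 12 pivalaldehyde
Product: 13 (2R,5R)-2-tert-butyl-5-methyl-1,3-dioxolan-4-one (cis)
Conditions: TsOH·H2O (cat.), pentane, reflux with water separator; crystallisation at −78 °C
Reagents that add atoms: none
Why: Acid-catalysed acetalisation of the α-hydroxy acid; the cis acetal is the thermodynamic product, is purified by crystallisation, and its acetal centre will relay the chirality.

Step 9
Reactants: 13 dioxolanone
Product: 14 (2R,5S)-2-tert-butyl-5-methyl-5-(prop-2-enyl)-1,3-dioxolan-4-one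
Conditions: LiN(i-Pr)2, THF, −78 °C; allyl bromide, −78 to −30 °C
Reagents that add atoms: allyl bromide, C=CCBr
Why: Enolate alkylation with self-regeneration of the stereocentre; the planar enolate is allylated on the face opposite the tert-butyl group, so allyl takes the place of the former hydrogen and the future C8 forms as one quaternary centre.

Step 10
Reactants: 14 allyl dioxolanone
Product: 15 (S)-2-hydroxy-N-methoxy-N,2-dimethylpent-4-enamide
Conditions: MeNH(OMe)·HCl, i-PrMgCl, THF, −20 to 0 °C
Reagents that add atoms: N,O-dimethylhydroxylamine hydrochloride, CNOC.Cl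
Why: Aminolysis of the acetal-lactone by the magnesium amide gives the Weinreb amide with release of pivalaldehyde; the quaternary centre cannot epimerise.

Step 11
Reactants: 15 hydroxy Weinreb amide
Product: 16 (S)-N-methoxy-N,2-dimethyl-2-(triethylsilyloxy)pent-4-enamide
Conditions: Et3SiOTf, 2,6-lutidine, CH2Cl2, 0 °C
Reagents that add atoms: triethylsilyl trifluoromethanesulfonate, CC[Si](CC)(CC)OS(=O)(=O)C(F)(F)F
Why: Silylation of the tertiary alcohol with a silyl triflate and a hindered base, which masks the hydroxyl for the organometallic and enolate steps.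

Step 12
Reactants: 16 silyloxy Weinreb amide
Product: 17 (S)-3-methyl-3-(triethylsilyloxy)hex-5-en-2-one (C6–C10 ketone fragment)
Conditions: MeMgBr, THF, 0 °C to rt
Reagents that add atoms: methylmagnesium bromide, C[Mg]Br
Why: Weinreb ketone synthesis; the chelated tetrahedral adduct stops the addition at the methyl ketone, whose only enolisable position is the future C6.

Step 13
Reactants: 17 ketone fragment; 10 allylic bromide
Product: 18 coupled C7 ketone (lactone of 10 whose C1 side chain is (E)-CH2CH=C(CH3)CH2CH2C(=O)C(CH3)(OSiEt3)CH2CH=CH2; 8S)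
Conditions: 17, LiN(i-Pr)2, THF, −78 °C; then 10, DMPU, −78 to −30 °C
Reagents that add atoms: none
Why: Alkylation of the kinetic lithium enolate (only the methyl side can enolise) by the primary allylic bromide in an SN2 reaction joins C5 to C6; the ketone enolate is too weak a base to deprotonate the lactone.

Step 14
Reactants: 18 coupled ketone
Product: 19 (7R,8S) secondary alcohol
Conditions: (S)-2-methyl-CBS-oxazaborolidine (0.3 equiv), catecholborane, toluene, −78 to −40 °C; MeOH, pH 7 buffer
Reagents that add atoms: none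
Why: Corey–Bakshi–Shibata reduction; the catalyst distinguishes the quaternary C8 side (large) from the C6 methylene side (small) and sets C7 (R) under reagent control, while catecholborane leaves the alkenes alone at this temperature.

Step 15
Reactants: 19 alcohol
Product: 21 2,5-cis-oxolane (C4–O–C7; 3R,4S,7R,8S) with free C3 hydroxyl, via epoxy alcohol 20 (not isolated)
Conditions: D-fructose-derived Shi ketone (0.3 equiv), KHSO5 (Oxone), K2CO3, Bu4NHSO4, Na2B4O7 buffer, MeCN–CH2(OMe)2, 0 °C; then camphorsulfonic acid (10 mol%), CH2Cl2, 0 °C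
Reagents that add atoms: potassium peroxymonosulfate, [K+].[O-]S(=O)(=O)OO
Why: Shi epoxidation of the only trisubstituted alkene gives the (3R,4R) epoxide under reagent control (the terminal alkene is much slower), and acid then triggers 5-exo opening by the C7 hydroxyl at tertiary C4 with inversion, which sets C4 (S) and leaves the epoxide oxygen as the C3 (R) hydroxyl.

Step 16
Reactants: 21 oxolane alcohol
Product: 22 C3 O-triisopropylsilyl ether of 21
Conditions: i-Pr3SiOTf, 2,6-lutidine, CH2Cl2, 0 °C to rt
Reagents that add atoms: triisopropylsilyl trifluoromethanesulfonate, CC(C)[Si](OS(=O)(=O)C(F)(F)F)(C(C)C)C(C)C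
Why: Silyl ether formation on the only free hydroxyl with a group that survives aqueous acid, oxidation and hydrogenation and is cleaved by fluoride at the end.

Step 17
Reactants: 22 bis-silyl ether acetal
Product: 23 C13 aldehyde with free tertiary C8 hydroxyl (C3 OSi(i-Pr)3 retained)
Conditions: CF3CO2H–H2O–CH2Cl2 (4:1:8), 0 °C to rt; used crude
Reagents that add atoms: water, O
Why: Acid-catalysed acetal hydrolysis; aqueous trifluoroacetic acid cleaves the deactivated C13 dimethyl acetal and the tertiary triethylsilyl ether, while the triisopropylsilyl ether, oxolane and lactone persist.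

Step 18
Reactants: 23 aldehyde
Product: 24 (12S,13S) homoallylic alcohol (C13 OH, C12 methyl, C11=CH2 vinyl; 12,13-anti, 13,14-anti)
Conditions: diisopropyl (R,R)-tartrate (E)-crotylboronate, 4 Å molecular sieves, toluene, −78 °C
Reagents that add atoms: diisopropyl (4R,5R)-2-[(E)-but-2-enyl]-1,3,2-dioxaborolane-4,5-dicarboxylate, C/C=C/CB1O[C@@H](C(=O)OC(C)C)[C@H](C(=O)OC(C)C)O1
Why: Allylboration through a closed chair (Zimmerman–Traxler) transition state; the E-crotyl geometry gives the 12,13-anti pair and the (R,R)-tartrate reagent attacks the Si face, which is also the Felkin–Anh face (matched case), fixing C12 (S) and giving C13 (S).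

Step 19
Reactants: 24 homoallylic alcohol
Product: 25 C13 ketone (12S; β,γ-unsaturated)
Conditions: Dess–Martin periodinane, NaHCO3, CH2Cl2, 0 °C
Reagents that add atoms: none
Why: Dess–Martin oxidation under bicarbonate buffer converts the secondary carbinol into the ketone without moving the double bond into conjugation; the tertiary C8 hydroxyl is inert.

Step 20
Reactants: 25 ketone
Product: 26 (12S,13R) alcohol (13,14-syn and 12,13-syn)
Conditions: LiBH(s-Bu)3, THF, −78 °C; AcOH quench at −78 °C
Reagents that add atoms: none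
Why: Felkin–Anh reduction; hydride adds anti to the C14–O bond with C14–H on the approach side, which sets C13 (R), and on this face C12 can also turn its hydrogen towards the hydride (methyl anti), so the dominant polar α-acyloxy effect meets no steric clash.

Step 21
Reactants: 26 diene diol
Product: 27 14-membered C10=C11 alkene (E/Z mixture; C13 and C8 hydroxyls free, C3 OSi(i-Pr)3, C15 CH2OBn)
Conditions: second-generation Grubbs catalyst RuCl2(=CHPh)(H2IMes)(PCy3) (10 mol%), CH2Cl2 (1 mM), 40 °C
Reagents that add atoms: none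
Why: Ring-closing metathesis of two monosubstituted alkenes forms the C10=C11 bond, driven by loss of ethylene at high dilution; the cis-oxolane and cis-lactone pre-organise the chain and the alkene geometry is irrelevant.

Step 22
Reactants: 27 macrocyclic alkene
Product: 28 saturated triol (C17 CH2OH, C13 OH, C8 OH; C3 OSi(i-Pr)3)
Conditions: H2 (1 atm), Pd/C (10%), EtOAc–EtOH, rt
Reagents that add atoms: none
Why: Heterogeneous hydrogenation saturates the disubstituted alkene and hydrogenolyses the benzyl ether in the same operation.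

Step 23
Reactants: 28 triol
Product: 30 α-methylene lactone diacetate with C3 OSi(i-Pr)3, via triacetate 29 (not isolated)
Conditions: Ac2O, Et3N, DMAP, CH2Cl2, 40 °C; then DBU, rt
Reagents that add atoms: acetic anhydride, CC(=O)OC(C)=O
Why: DMAP-catalysed acylation esterifies the primary, the secondary C13 and (on warming) the tertiary C8 hydroxyl, and DBU then removes the acidic C15–H and expels the C17 acetate (E1cB β-elimination) to give the α-methylene lactone, which erases the C15 centre.

Step 24
Reactants: 30 silyl ether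
Product: 31 target (CID10479028)
Conditions: HF·pyridine, pyridine–THF, 0 °C to rt
Reagents that add atoms: none
Why: Fluoride-mediated desilylation removes the triisopropylsilyl group without touching the two acetates or the Michael-acceptor lactone.

Compound list
1 | (S)-cyclopent-2-enylacetic acid | OC(=O)C[C@H]1C=CCC1 | starting material
2 | (3aS,6R,6aR)-6-iodohexahydro-2H-cyclopenta[b]furan-2-one | O=C1C[C@@H]2CC[C@@H](I)[C@@H]2O1 | intermediate
3 | (3aS,6aR)-3,3a,4,6a-tetrahydro-2H-cyclopenta[b]furan-2-one | O=C1C[C@@H]2CC=C[C@@H]2O1 | intermediate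
4 | (3R,3aS,6aS)-3-(benzyloxymethyl)-3,3a,4,6a-tetrahydro-2H-cyclopenta[b]furan-2-one | O=C1[C@@H](COCc2ccccc2)[C@@H]3CC=C[C@@H]3O1 | intermediate
5 | methoxyhydroperoxide aldehyde (C13 CHO, C3 CH(OMe)OOH, C3 epimers) | O=C1[C@@H](COCc2ccccc2)[C@H](CC(OC)OO)[C@H](C=O)O1 | intermediate (not isolated)
6 | methoxyhydroperoxide acetal (C13 CH(OMe)2, C3 CH(OMe)OOH) | O=C1[C@@H](COCc2ccccc2)[C@H](CC(OC)OO)[C@H](C(OC)OC)O1 | intermediate (not isolated)
7 | 2-[(2R,3S,4R)-4-(benzyloxymethyl)-2-(dimethoxymethyl)-5-oxooxolan-3-yl]acetaldehyde | O=C1[C@@H](COCc2ccccc2)[C@H](CC=O)[C@H](C(OC)OC)O1 | intermediate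
8 | (E)-4-[(2R,3S,4R)-4-(benzyloxymethyl)-2-(dimethoxymethyl)-5-oxooxolan-3-yl]-2-methylbut-2-enal | O=C1[C@@H](COCc2ccccc2)[C@H](C/C=C(\C)C=O)[C@H](C(OC)OC)O1 | intermediate
9 | (E)-allylic alcohol from 8 (C5 OH) | O=C1[C@@H](COCc2ccccc2)[C@H](C/C=C(\C)CO)[C@H](C(OC)OC)O1 | intermediate
10 | (E)-allylic bromide from 9 (C5 Br) | O=C1[C@@H](COCc2ccccc2)[C@H](C/C=C(\C)CBr)[C@H](C(OC)OC)O1 | intermediate
11 | (R)-lactic acid | C[C@@H](O)C(=O)O | starting material
12 | pivalaldehyde | CC(C)(C)C=O | starting material
13 | (2R,5R)-2-tert-butyl-5-methyl-1,3-dioxolan-4-one | C[C@H]1O[C@H](OC1=O)C(C)(C)C | intermediate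
14 | (2R,5S)-2-tert-butyl-5-methyl-5-(prop-2-enyl)-1,3-dioxolan-4-one | C[C@@]1(CC=C)O[C@H](OC1=O)C(C)(C)C | intermediate
15 | (S)-2-hydroxy-N-methoxy-N,2-dimethylpent-4-enamide | C=CC[C@](C)(O)C(=O)N(C)OC | intermediate
16 | (S)-N-methoxy-N,2-dimethyl-2-(triethylsilyloxy)pent-4-enamide | C=CC[C@](C)(O[Si](CC)(CC)CC)C(=O)N(C)OC | intermediate
17 | (S)-3-methyl-3-(triethylsilyloxy)hex-5-en-2-one | C=CC[C@](C)(O[Si](CC)(CC)CC)C(C)=O | intermediate
18 | coupled C7 ketone (8S; C3=C4 E; C13 dimethyl acetal) | O=C1[C@@H](COCc2ccccc2)[C@H](C/C=C(\C)CCC(=O)[C@@](C)(O[Si](CC)(CC)CC)CC=C)[C@H](C(OC)OC)O1 | intermediate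
19 | (7R,8S) alcohol | O=C1[C@@H](COCc2ccccc2)[C@H](C/C=C(\C)CC[C@@H](O)[C@@](C)(O[Si](CC)(CC)CC)CC=C)[C@H](C(OC)OC)O1 | intermediate
20 | (3R,4R)-epoxy alcohol | O=C1[C@@H](COCc2ccccc2)[C@H](C[C@H]3O[C@]3(C)CC[C@@H](O)[C@@](C)(O[Si](CC)(CC)CC)CC=C)[C@H](C(OC)OC)O1 | intermediate (not isolated)
21 | 2,5-cis-oxolane (3R,4S,7R,8S), C3 OH, C8 OSiEt3 | O=C1[C@@H](COCc2ccccc2)[C@H](C[C@@H](O)[C@]3(C)CC[C@@H](O3)[C@@](C)(O[Si](CC)(CC)CC)CC=C)[C@H](C(OC)OC)O1 | intermediate
22 | C3 O-triisopropylsilyl ether of 21 | O=C1[C@@H](COCc2ccccc2)[C@H](C[C@@H](O[Si](C(C)C)(C(C)C)C(C)C)[C@]3(C)CC[C@@H](O3)[C@@](C)(O[Si](CC)(CC)CC)CC=C)[C@H](C(OC)OC)O1 | intermediate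
23 | C13 aldehyde, C8 OH free | O=C1[C@@H](COCc2ccccc2)[C@H](C[C@@H](O[Si](C(C)C)(C(C)C)C(C)C)[C@]3(C)CC[C@@H](O3)[C@@](C)(O)CC=C)[C@H](C=O)O1 | intermediate
24 | (12S,13S) homoallylic alcohol | O=C1[C@@H](COCc2ccccc2)[C@H](C[C@@H](O[Si](C(C)C)(C(C)C)C(C)C)[C@]3(C)CC[C@@H](O3)[C@@](C)(O)CC=C)[C@H]([C@@H](O)[C@@H](C)C=C)O1 | intermediate
25 | C13 ketone (12S) | O=C1[C@@H](COCc2ccccc2)[C@H](C[C@@H](O[Si](C(C)C)(C(C)C)C(C)C)[C@]3(C)CC[C@@H](O3)[C@@](C)(O)CC=C)[C@H](C(=O)[C@@H](C)C=C)O1 | intermediate
26 | (12S,13R) alcohol | O=C1[C@@H](COCc2ccccc2)[C@H](C[C@@H](O[Si](C(C)C)(C(C)C)C(C)C)[C@]3(C)CC[C@@H](O3)[C@@](C)(O)CC=C)[C@H]([C@H](O)[C@@H](C)C=C)O1 | intermediate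
27 | macrocyclic C10=C11 alkene (E/Z), C15 CH2OBn | C(OCc4ccccc4)[C@@H]1C(=O)O[C@H]2[C@H](O)[C@@H](C)C=CC[C@](C)(O)[C@H]3CC[C@](C)(O3)[C@H](O[Si](C(C)C)(C(C)C)C(C)C)C[C@@H]12 | intermediate
28 | saturated triol | OC[C@@H]1C(=O)O[C@H]2[C@H](O)[C@@H](C)CCC[C@](C)(O)[C@H]3CC[C@](C)(O3)[C@H](O[Si](C(C)C)(C(C)C)C(C)C)C[C@@H]12 | intermediate
29 | triacetate | CC(=O)OC[C@@H]1C(=O)O[C@H]2[C@H](OC(C)=O)[C@@H](C)CCC[C@](C)(OC(C)=O)[C@H]3CC[C@](C)(O3)[C@H](O[Si](C(C)C)(C(C)C)C(C)C)C[C@@H]12 | intermediate (not isolated)
30 | C3 O-triisopropylsilyl ether of the target | C=C1C(=O)O[C@H]2[C@H](OC(C)=O)[C@@H](C)CCC[C@](C)(OC(C)=O)[C@H]3CC[C@](C)(O3)[C@H](O[Si](C(C)C)(C(C)C)C(C)C)C[C@@H]12 | intermediate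
31 | CID10479028 (1S,3R,4S,7R,8S,12S,13R,14R) | C=C1C(=O)O[C@H]2[C@H](OC(C)=O)[C@@H](C)CCC[C@](C)(OC(C)=O)[C@H]3CC[C@](C)(O3)[C@H](O)C[C@@H]12 | target

Total step count: 24. Longest linear sequence: 19 steps (1 to 31 through steps 1–7 and 13–24); the ketone fragment 17 takes 5 steps (8–12).

Steps most likely to fail

Step 4. The primary ozonide may fragment with poor regioselectivity, or the deactivated C13 aldehyde may acetalise incompletely, so the two chain ends lose their differentiation; the α-acyloxy aldehyde may also epimerise at C14 through its enol. Fallback: setting out from 4, ozonolysis with NaBH4 work-up would give lactone diol F1. t-BuPh2SiCl and imidazole at −20 °C should silylate the unhindered C3 hydroxyl selectively (the C13 hydroxyl sits next to the substituted lactone carbon) to give C3 silyl ether F2. Dess–Martin oxidation of the C13 hydroxyl gives C13 aldehyde F3, HC(OMe)3 with pyridinium tosylate in methanol gives dimethyl acetal F4, Bu4NF buffered with AcOH gives primary alcohol F5, and a second Dess–Martin oxidation comes back to the route at 7.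

Step 20. The two α-stereocentres may compete for control of the hydride trajectory (poor facial selectivity), and the basic hydride may move the β,γ-double bond into conjugation with loss of the C12 configuration. Fallback: setting out from 24 (steps 19 and 20 are bypassed), a Mitsunobu inversion (PPh3, diisopropyl azodicarboxylate, chloroacetic acid, toluene, 0 °C to rt) would give 13R chloroacetate F6 by SN2 displacement at C13. Thiourea and NaHCO3 in ethanol then remove the chloroacetyl group, and the route is rejoined at 26.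

Step 21. Intermolecular metathesis (oligomerisation) may outrun ring closure, and the two free hydroxyls may sequester the ruthenium carbene. Fallback: setting out from 25, the ring is closed before C13 is reduced. The sp2 C13 removes the free carbinol and one gauche interaction along C12–C14, and the same catalyst at high dilution would give macrocyclic ketone F7. Reduction with LiBH(s-Bu)3 at −78 °C (hydride again anti to the C14–O bond, now from the ring periphery; the facial outcome would have to be confirmed) comes back to the route at 27.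

Further compounds
F1 | step 4 | lactone diol (C3 and C13 primary hydroxyls) | O=C1[C@@H](COCc2ccccc2)[C@H](CCO)[C@H](CO)O1
F2 | step 4 | C3 tert-butyldiphenylsilyl ether | O=C1[C@@H](COCc2ccccc2)[C@H](CCO[Si](c3ccccc3)(c4ccccc4)C(C)(C)C)[C@H](CO)O1
F3 | step 4 | C13 aldehyde | O=C1[C@@H](COCc2ccccc2)[C@H](CCO[Si](c3ccccc3)(c4ccccc4)C(C)(C)C)[C@H](C=O)O1
F4 | step 4 | C13 dimethyl acetal | O=C1[C@@H](COCc2ccccc2)[C@H](CCO[Si](c3ccccc3)(c4ccccc4)C(C)(C)C)[C@H](C(OC)OC)O1
F5 | step 4 | C3 primary alcohol | O=C1[C@@H](COCc2ccccc2)[C@H](CCO)[C@H](C(OC)OC)O1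
F6 | step 20 | 13R chloroacetate | O=C1[C@@H](COCc2ccccc2)[C@H](C[C@@H](O[Si](C(C)C)(C(C)C)C(C)C)[C@]3(C)CC[C@@H](O3)[C@@](C)(O)CC=C)[C@H]([C@H](OC(=O)CCl)[C@@H](C)C=C)O1
F7 | step 21 | macrocyclic C13 ketone (C10=C11, E/Z) | C(OCc4ccccc4)[C@@H]1C(=O)O[C@H]2C(=O)[C@@H](C)C=CC[C@](C)(O)[C@H]3CC[C@](C)(O3)[C@H](O[Si](C(C)C)(C(C)C)C(C)C)C[C@@H]12
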